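**Retrosynthetic overview**
1. C9/C10: the target comes from a 9β,10β-epoxy ene-dione and angelic acid (SN2 at C9 with inversion). The C6=C7 bond and the acetyl group come from C-acetylation and selenoxide elimination of an epoxy ketone, and the epoxide from nucleophilic epoxidation of a 3β-acetoxy-4β,5β-dimethyloctalone.
2. Rings A and B, C4 and C5: the octalone comes from a ten-membered (E,E)-dienone acetate in one transannular cascade. C5–C10 closes onto the Lewis-acid-activated enone, then a 1,2-H shift (C5→C4) and a 1,2-Me shift (C10→C5) follow. This is the germacrane → eudesmyl cation → eremophilane path.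
3. The ten-membered ring comes from an acyclic vinyl-epoxide β-keto ester by π-allylpalladium closure of C6–C7, the farnesyl C1–C10 bond. The epoxide oxygen becomes the C3 oxygen.
4. The chain comes from methyl geranate, CH2 (Wittig) and tert-butyl acetate (Claisen). The only reagent-controlled stereocentre, C3, is set by a Sharpless epoxidation and relays to C4, C5, C9 and C10.
5. Ring order: the ten-membered carbocycle first, then rings A and B together in the transannular step.

Assumption: eremophilane numbering is used throughout (decalin C1–C10, C14 = methyl on C5, C15 = methyl on C4, acetyl = C11/C13). β is the face of the C5 methyl group. Commercial methyl geranate is taken as the pure 2E isomer.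

**Step 1**
Reactants: 1 methyl geranate [methyl (2E)-3,7-dimethylocta-2,6-dienoate]
Product: 2 methyl (2E,6E)-8-hydroxy-3,7-dimethylocta-2,6-dienoate
Conditions: SeO2 (0.2 equiv), tBuOOH (3 equiv), CH2Cl2, 0 °C → rt
Reagents that add atoms: tert-butyl hydroperoxide, CC(C)(C)OO (oxygen atom, passed on through the catalyst SeO2, O=[Se]=O)
Why: SeO2-catalysed allylic oxidation (ene reaction then 2,3-sigmatropic shift) attacks only the electron-rich 6,7-olefin and, as is general for trisubstituted olefins, hydroxylates the methyl group trans to the chain, giving the 6E allylic alcohol while the conjugated 2,3-olefin is inert.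

**Step 2**
Reactants: 2 methyl (2E,6E)-8-hydroxy-3,7-dimethylocta-2,6-dienoate
Product: 3 methyl (2E)-5-[(2S,3S)-3-(hydroxymethyl)-3-methyloxiran-2-yl]-3-methylpent-2-enoate
Conditions: Ti(OiPr)4 (10 mol %), L-(+)-diethyl tartrate (12 mol %), tBuOOH, 4 Å MS, CH2Cl2, −20 °C
Reagents that add atoms: tert-butyl hydroperoxide, CC(C)(C)OO
Why: Sharpless asymmetric epoxidation, in which the allylic hydroxyl binds titanium so that only the 6,7-olefin reacts and L-(+)-tartrate delivers oxygen to the face that gives the 2S,3S epoxy alcohol (as for other E-2-methylalk-2-en-1-ols), thereby fixing the future C3–O stereocentre as S.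

**Step 3**
Reactants: 3 methyl (2E)-5-[(2S,3S)-3-(hydroxymethyl)-3-methyloxiran-2-yl]-3-methylpent-2-enoate
Product: 4 methyl (2E)-5-[(2S,3R)-3-formyl-3-methyloxiran-2-yl]-3-methylpent-2-enoate
Conditions: TEMPO (10 mol %), PhI(OAc)2, CH2Cl2, rt
Reagents that add atoms: none
Why: Oxoammonium (TEMPO) oxidation of the primary alcohol stops at the aldehyde under nearly neutral conditions that leave epoxide and enoate alone, and the α-carbon is quaternary so nothing can epimerise (the descriptor becomes R only because CHO outranks the ring carbon).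

**Step 4**
Reactants: 4 methyl (2E)-5-[(2S,3R)-3-formyl-3-methyloxiran-2-yl]-3-methylpent-2-enoate; 5 methyltriphenylphosphonium bromide
Product: 6 methyl (2E)-5-[(2S,3S)-3-ethenyl-3-methyloxiran-2-yl]-3-methylpent-2-enoate
Conditions: 5, KOtBu, THF, 0 °C; then 4, −78 → 0 °C
Reagents that add atoms: methyltriphenylphosphonium bromide, C[P+](c1ccccc1)(c1ccccc1)c1ccccc1.[Br-]
Why: Wittig methylenation of the non-enolisable epoxy aldehyde is faster than any attack on the conjugated ester, supplies C6 and turns the epoxide into the vinyl epoxide needed for π-allyl formation without touching either stereocentre.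

**Step 5**
Reactants: 6 methyl (2E)-5-[(2S,3S)-3-ethenyl-3-methyloxiran-2-yl]-3-methylpent-2-enoate; 7 tert-butyl acetate
Product: 8 tert-butyl (4E)-7-[(2S,3S)-3-ethenyl-3-methyloxiran-2-yl]-5-methyl-3-oxohept-4-enoate
Conditions: 7, LiN(iPr)2 (3.2 equiv each), THF, −78 °C; then 6, −78 → −10 °C; AcOH quench
Reagents that add atoms: tert-butyl acetate, CC(=O)OC(C)(C)C
Why: Crossed Claisen condensation, in which the lithium enolate of tert-butyl acetate acylates at the methyl ester (β,β-disubstitution blocks conjugate addition and the unactivated trisubstituted epoxide is inert at low temperature) and deprotonation of the product by a second equivalent drives the reaction, so the 2E enoate geometry is carried into the 4E enone.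

**Step 6**
Reactants: 8 tert-butyl (4E)-7-[(2S,3S)-3-ethenyl-3-methyloxiran-2-yl]-5-methyl-3-oxohept-4-enoate
Product: 9 tert-butyl (3E,7S,8E)-7-hydroxy-4,8-dimethyl-2-oxocyclodeca-3,8-diene-1-carboxylate (C1 epimers)
Conditions: Pd(PPh3)4 (5 mol %), dppe (5 mol %), THF, 60 °C, syringe-pump addition (final 0.004 M)
Reagents that add atoms: none
Why: Tsuji–Trost cycloisomerisation of a vinyl epoxide, in which zerovalent palladium ionises the tertiary allylic C4–O bond, the freed C3 alkoxide deprotonates the β-keto ester so no external base is needed, and the soft enolate attacks the unhindered CH2 terminus C6 of the syn π-allyl complex under pseudo-high dilution, closing the ten-membered ring at the C6–C7 bond (farnesyl C1–C10) that the cyclase makes, giving the E C4=C5 olefin and leaving the C3–O bond (S) untouched while C7 forms as an inconsequential epimer mixture.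

**Step 7**
Reactants: 9 tert-butyl (3E,7S,8E)-7-hydroxy-4,8-dimethyl-2-oxocyclodeca-3,8-diene-1-carboxylate; 10 acetic anhydride
Product: 13 (1S,2E,7E)-2,8-dimethyl-6-oxocyclodeca-2,7-dien-1-yl acetate, via acetate tert-butyl ester 11 (not isolated), via acetate β-keto acid 12 (not isolated)
Conditions: 10, pyridine, DMAP (cat.), toluene, rt; then H2O, 110 °C
Reagents that add atoms: acetic anhydride, CC(=O)OC(C)=O
Why: DMAP-catalysed acetylation of the secondary allylic alcohol with retention at C3 is followed in the same flask by neutral thermolysis of the tert-butyl β-keto ester in the presence of water, giving the β-keto acid that decarboxylates at once, which removes the activating group and the C7 stereocentre without any strong acid that could trigger premature transannular reaction.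

**Step 8**
Reactants: 13 (1S,2E,7E)-2,8-dimethyl-6-oxocyclodeca-2,7-dien-1-yl acetate
Product: 15 (1R,2S,8aR)-1,8a-dimethyl-6-oxo-1,2,3,4,6,7,8,8a-octahydronaphthalen-2-yl acetate (3β-acetoxy-11,12,13-trinoreremophil-9-en-8-one), via eudesm-4-yl cation aluminium enolate 14 (not isolated)
Conditions: MeAlCl2 (3 equiv), CH2Cl2 (0.01 M), −78 → −20 °C; then H2O
Reagents that add atoms: none
Why: Proposed new method: MeAlCl2 turns the enone into a vinylogous oxocarbenium ion whose C10 plays the part of the protonated germacrene, the E C4=C5 olefin attacks it transannularly through C5 in a chair–chair array that keeps the aluminium-complexed 3-acetoxy group equatorial and in the nodal plane of the developing C4 cation (giving the 5α-H, 10β-Me zwitterion 14), and, since no base is present, the antiperiplanar 1,2-hydride shift C5→C4 on the α face and 1,2-methyl shift C10→C5 on the β face move the charge away from the acetoxy-bearing carbon until the aluminium enolate quenches it irreversibly as the conjugated enone, which sets 4β-Me and 5β-Me cis to each other and to 3β-OAc; the closest known reaction type is the alkylaluminium-halide-induced conjugate addition of alkenes to enones in which the zwitterion undergoes two 1,2-hydride or alkyl shifts to regenerate an enone, and the sequence copies the germacrene A → eudesmyl cation → eremophilenyl cation path of aristolochene-type cyclases.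

**Step 9**
Reactants: 15 3β-acetoxy-11,12,13-trinoreremophil-9-en-8-one
Product: 16 (3S,4R,5R,9R,10R)-3-acetoxy-9,10-epoxy-11,12,13-trinoreremophilan-8-one (9β,10β-epoxide)
Conditions: 30% H2O2, NaOH (0.3 equiv), MeOH/CH2Cl2, 0 °C
Reagents that add atoms: hydrogen peroxide, OO
Why: Weitz–Scheffer nucleophilic epoxidation, in which hydroperoxide adds axially to C10 on the face of the angular methyl group so that the enolate develops in a chair, cis-fused ring, the same preference that makes alkaline H2O2 give mainly the β-epoxides of steroidal 4-en-3-ones and 10-methyloctalones, which sets 10β-O and 9β-O while catalytic base at 0 °C spares the hindered axial acetate.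

**Step 10**
Reactants: 16 3β-acetoxy-9β,10β-epoxy-11,12,13-trinoreremophilan-8-one; 17 1-acetylbenzotriazole
Product: 18 3β-acetoxy-9β,10β-epoxy-13-noreremophilane-8,11-dione (enolised at C7)
Conditions: LiN(SiMe3)2 (2.1 equiv), THF, −78 °C; then 17, −78 → −30 °C; AcOH quench
Reagents that add atoms: 1-acetylbenzotriazole, CC(=O)n1nnc2ccccc12
Why: Claisen-type C-acylation, since kinetic deprotonation can only occur at C7 (C9 is an epoxide carbon and the acetate is far less acidic), N-acylbenzotriazoles are established C-selective acylating agents for ketone lithium enolates, and the second equivalent of base stores the product as its chelated enolate, so C11 and C13 are installed and C7 is left as an enolised, stereochemically irrelevant centre.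

**Step 11**
Reactants: 18 3β-acetoxy-9β,10β-epoxy-13-noreremophilane-8,11-dione
Product: 21 3β-acetoxy-9β,10β-epoxy-13-noreremophil-6-ene-8,11-dione, via C7 phenylselenide 19 (not isolated), via C7 selenoxide 20 (not isolated)
Conditions: PhSeCl, pyridine, CH2Cl2, 0 °C; then mCPBA, −78 → 0 °C
Reagents that add atoms: none
Why: Selenenylation of the enolised β-diketone at C7 and selenoxide syn-elimination, which can only take a hydrogen from C6 because the other two neighbours of C7 are carbonyl carbons, give the 2-acyl enone below 0 °C, selenium being oxidised far faster than any other group present and no stereocentre being touched.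

**Step 12**
Reactants: 21 3β-acetoxy-9β,10β-epoxy-13-noreremophil-6-ene-8,11-dione; 22 angelic acid [(Z)-2-methylbut-2-enoic acid]
Product: 23 (3S,4R,5R,9S,10R)-3-acetoxy-9-angeloyloxy-10-hydroxy-13-noreremophil-6-ene-8,11-dione (CNP0196241.1)
Conditions: 22 (4 equiv), Cs2CO3 (0.5 equiv), DMF, 40 °C
Reagents that add atoms: angelic acid, C/C=C(/C)C(=O)O
Why: SN2 opening of an α,β-epoxy ketone at the carbonyl-activated secondary carbon, in which angelate attacks C9 from the α face anti to the C9–O bond, as nucleophiles do at C4 of steroidal 4β,5β-epoxy-3-ketones, so C9 is inverted to 9α-OAng while the C10–O bond is kept as the 10β-alcohol, the excess acid protonates the alkoxide at once (no retro-aldol or dehydration), addition to C6 is reversible, and the Z geometry of the angelate is stable at 40 °C.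

**Compound list**
1 | methyl geranate | COC(=O)/C=C(\C)CCC=C(C)C | starting material
2 | methyl (2E,6E)-8-hydroxy-3,7-dimethylocta-2,6-dienoate | COC(=O)/C=C(\C)CC/C=C(\C)CO | intermediate
3 | methyl (2E)-5-[(2S,3S)-3-(hydroxymethyl)-3-methyloxiran-2-yl]-3-methylpent-2-enoate | COC(=O)/C=C(\C)CC[C@@H]1O[C@@]1(C)CO | intermediate
4 | methyl (2E)-5-[(2S,3R)-3-formyl-3-methyloxiran-2-yl]-3-methylpent-2-enoate | COC(=O)/C=C(\C)CC[C@@H]1O[C@@]1(C)C=O | intermediate
5 | methyltriphenylphosphonium bromide | C[P+](c1ccccc1)(c1ccccc1)c1ccccc1.[Br-] | starting material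
6 | methyl (2E)-5-[(2S,3S)-3-ethenyl-3-methyloxiran-2-yl]-3-methylpent-2-enoate | COC(=O)/C=C(\C)CC[C@@H]1O[C@@]1(C)C=C | intermediate
7 | tert-butyl acetate | CC(=O)OC(C)(C)C | starting material
8 | tert-butyl (4E)-7-[(2S,3S)-3-ethenyl-3-methyloxiran-2-yl]-5-methyl-3-oxohept-4-enoate | CC(C)(C)OC(=O)CC(=O)/C=C(\C)CC[C@@H]1O[C@@]1(C)C=C | intermediate
9 | tert-butyl (3E,7S,8E)-7-hydroxy-4,8-dimethyl-2-oxocyclodeca-3,8-diene-1-carboxylate (C1 epimers) | O=C1/C=C(\C)CC[C@H](O)/C(C)=C/CC1C(=O)OC(C)(C)C | intermediate
10 | acetic anhydride | CC(=O)OC(C)=O | starting material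
11 | tert-butyl (3E,7S,8E)-7-acetoxy-4,8-dimethyl-2-oxocyclodeca-3,8-diene-1-carboxylate | O=C1/C=C(\C)CC[C@H](OC(C)=O)/C(C)=C/CC1C(=O)OC(C)(C)C | intermediate
12 | (3E,7S,8E)-7-acetoxy-4,8-dimethyl-2-oxocyclodeca-3,8-diene-1-carboxylic acid | O=C1/C=C(\C)CC[C@H](OC(C)=O)/C(C)=C/CC1C(=O)O | intermediate
13 | (1S,2E,7E)-2,8-dimethyl-6-oxocyclodeca-2,7-dien-1-yl acetate | O=C1/C=C(\C)CC[C@H](OC(C)=O)/C(C)=C/CC1 | intermediate
14 | MeAlCl2-bound 8-enolate of the 3β-acetoxy-5αH-11,12,13-trinoreudesm-4-yl cation (zwitterion) | CC(=O)O[C@H]1CC[C@]2(C)C=C(O[Al-](C)(Cl)Cl)CC[C@H]2[C+]1C | intermediate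
15 | (1R,2S,8aR)-1,8a-dimethyl-6-oxo-1,2,3,4,6,7,8,8a-octahydronaphthalen-2-yl acetate | CC(=O)O[C@H]1CCC2=CC(=O)CC[C@]2(C)[C@H]1C | intermediate
16 | (3S,4R,5R,9R,10R)-3-acetoxy-9,10-epoxy-11,12,13-trinoreremophilan-8-one | CC(=O)O[C@H]1CC[C@]23O[C@H]2C(=O)CC[C@]3(C)[C@H]1C | intermediate
17 | 1-acetylbenzotriazole | CC(=O)n1nnc2ccccc12 | starting material
18 | 3β-acetoxy-9β,10β-epoxy-13-noreremophilane-8,11-dione (drawn as diketone, C7 undefined) | CC(=O)O[C@H]1CC[C@]23O[C@H]2C(=O)C(C(C)=O)C[C@]3(C)[C@H]1C | intermediate
19 | 7-phenylselanyl derivative of 18 | CC(=O)O[C@H]1CC[C@]23O[C@H]2C(=O)C(C(C)=O)([Se]c4ccccc4)C[C@]3(C)[C@H]1C | intermediate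
20 | 7-phenylseleninyl derivative of 18 | CC(=O)O[C@H]1CC[C@]23O[C@H]2C(=O)C(C(C)=O)([Se](=O)c4ccccc4)C[C@]3(C)[C@H]1C | intermediate
21 | 3β-acetoxy-9β,10β-epoxy-13-noreremophil-6-ene-8,11-dione | CC(=O)O[C@H]1CC[C@]23O[C@H]2C(=O)C(C(C)=O)=C[C@]3(C)[C@H]1C | intermediate
22 | angelic acid | C/C=C(/C)C(=O)O | starting material
23 | (3S,4R,5R,9S,10R)-3-acetoxy-9-angeloyloxy-10-hydroxy-13-noreremophil-6-ene-8,11-dione | C/C=C(/C)C(=O)O[C@@H]1C(=O)C(C(C)=O)=C[C@]2(C)[C@@H](C)[C@@H](OC(C)=O)CC[C@]12O | target

**Totals**
Total step count: 12. Longest linear sequence: 12 (from 1).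

**Steps most likely to fail**

Step 8. The charge may be lost by proton loss or acetate participation before both shifts have happened. The fold may also place the acetoxy group axially. The fallback separates ring closure from rearrangement and sets out from 13. Me2AlCl is a weaker Lewis acid that also scavenges protons. In CH2Cl2 at −78 °C it should stop after the transannular closure at the ene-type product 3β-acetoxy-5αH-11,12,13-trinoreudesm-4(15)-en-8-one F3, which is isolated. CF3SO3H in (CF3)2CHOH/CH2Cl2 then reprotonates the exocyclic olefin to the same C4 cation under equilibrating conditions. Olefinic products re-enter the cation manifold, and only the conjugated enone leaves it, because it is protonated on oxygen and not on carbon. The material therefore drains to 15, where the route is rejoined.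

Step 6. Outer-sphere attack of the stabilised enolate may be too slow for a ten-membered ring, so oligomers or isomerised epoxide would form. The fallback closes the ring at the metal with loss of CO2 and sets out from 6. Condensation with LiCH2CO2Li (from AcOH and two equivalents of LiN(iPr)2), followed by a cold pH 4.5 work-up, gives (4E)-7-[(2S,3S)-3-ethenyl-3-methyloxiran-2-yl]-5-methyl-3-oxohept-4-enoic acid F1, which is used at once. With Pd(PPh3)4 under slow addition the acid protonates the alkoxide and its carboxylate binds the π-allylpalladium unit. Decarboxylation leaves enolate and allyl on the same metal, and reductive elimination gives (2E,6S,7E)-6-hydroxy-3,7-dimethylcyclodeca-2,7-dien-1-one F2. This is the intramolecular form of the known decarboxylative allylation of β-keto acids by diene monoepoxides. Acetylation (Ac2O, pyridine, DMAP) comes back to the route at 13.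

Step 12. Angelate is a weak and hindered nucleophile, so dehydration to the diosphenol ester or attack at C6 may win. The fallback opens the epoxide with a small carboxylate and esterifies afterwards, setting out from 21. HCO2Cs/HCO2H in DMF opens the epoxide at C9 to 3β-acetoxy-9α-formyloxy-10β-hydroxy-13-noreremophil-6-ene-8,11-dione F4. KHCO3 in MeOH at 0 °C removes only the formate and gives 3β-acetoxy-9α,10β-dihydroxy-13-noreremophil-6-ene-8,11-dione F5. The secondary 9-OH alone is then acylated with the mixed anhydride made from 22 and 2,4,6-trichlorobenzoyl chloride (Et3N, then DMAP, toluene). This arrives at 23.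

**Further compounds**
F1 | step 6 | (4E)-7-[(2S,3S)-3-ethenyl-3-methyloxiran-2-yl]-5-methyl-3-oxohept-4-enoic acid | OC(=O)CC(=O)/C=C(\C)CC[C@@H]1O[C@@]1(C)C=C
F2 | step 6 | (2E,6S,7E)-6-hydroxy-3,7-dimethylcyclodeca-2,7-dien-1-one | O=C1/C=C(\C)CC[C@H](O)/C(C)=C/CC1
F3 | step 8 | 3β-acetoxy-5αH-11,12,13-trinoreudesm-4(15)-en-8-one | CC(=O)O[C@H]1CC[C@]2(C)CC(=O)CC[C@H]2C1=C
F4 | step 12 | 3β-acetoxy-9α-formyloxy-10β-hydroxy-13-noreremophil-6-ene-8,11-dione | O=CO[C@@H]1C(=O)C(C(C)=O)=C[C@]2(C)[C@@H](C)[C@@H](OC(C)=O)CC[C@]12O
F5 | step 12 | 3β-acetoxy-9α,10β-dihydroxy-13-noreremophil-6-ene-8,11-dione | O[C@@H]1C(=O)C(C(C)=O)=C[C@]2(C)[C@@H](C)[C@@H](OC(C)=O)CC[C@]12O
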